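The ten-membered carbocycle (ring A, C1–C10) is opened at both bonds to C2. C2 is a ketone carbon whose two neighbours are each allylic: C1 to the exocyclic C10=C14 alkene and C3 to the endocyclic C4=C5 alkene. One palladium-catalysed carbonylative allyl–allyl Stille coupling brings in carbon monoxide as C2. It forms C2–C3 and C1–C2 and closes ring A onto the finished α-methylene lactone (ring B), so the cyclisation product is the target itself. The precursor 23 is the acyclic (E)-C3 allylic chloride and C1 allyltributylstannane, already carrying ring B and the C8 and C15 acetates. Tin enters only two steps before the cyclisation.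

Key step: step 16

Convention: the germacrane numbering of 25 is used for every intermediate. Ring A = C1–C10; ring B = O, C6, C7, C11, C12; C13 = lactone methylene carbon; C14 = methylene carbon on C10; C15 = acetoxymethyl carbon on C4.

Assumption: C11 in 5–8, 11, 13–18, 21 and 22 is drawn with C13 trans to the C7 substituent, the expected outcome of step 3. This centre becomes sp2 in step 15, so its configuration has no bearing on the result.

Step 1
Reactants: 1 (S)-5-(hydroxymethyl)furan-2(5H)-one
Product: 2 (S)-5-[(tert-butyldimethylsilyloxy)methyl]furan-2(5H)-one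
Conditions: TBSCl, imidazole, DMF, 0 °C → rt
Reagents that add atoms: tert-butyldimethylsilyl chloride, CC(C)(C)[Si](C)(C)Cl
Why: Imidazole-promoted silylation of the primary alcohol gives a bulky, light-transparent ether that shields one face of the butenolide in step 2 and tolerates LDA in step 3, while C6 is taken unchanged from the chiral pool.

Step 2
Reactants: 2 silyl ether of the butenolide; 3 1,3-dioxolane (also the solvent)
Product: 4 (4S,5S)-5-[(tert-butyldimethylsilyloxy)methyl]-4-(1,3-dioxolan-2-yl)dihydrofuran-2(3H)-one (C6/C7 trans)
Conditions: hν (Hg lamp, Pyrex), Ph2CO (10 mol %), neat 3, degassed, 0–10 °C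
Reagents that add atoms: none
Why: Triplet benzophenone abstracts the acetal hydrogen of 3, and the nucleophilic dioxolan-2-yl radical adds to C7 of the electron-poor butenolide (photochemical Giese-type conjugate addition) from the face opposite the C6 silyloxymethyl group, which sets C7 trans to C6 and delivers C8 as a masked aldehyde.

Step 3
Reactants: 4 trans dioxolanyl lactone
Product: 5 (3R,4S,5S)-5-[(tert-butyldimethylsilyloxy)methyl]-4-(1,3-dioxolan-2-yl)-3-(hydroxymethyl)dihydrofuran-2(3H)-one
Conditions: LDA, THF, −78 °C; CH2O (gas, from cracked paraformaldehyde), −78 → −30 °C; aq NH4Cl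
Reagents that add atoms: formaldehyde, C=O
Why: Aldol-type hydroxymethylation of the lithium lactone enolate should place C13 anti to the C7 dioxolanyl group, and the new C11 centre is only transient because step 15 erases it.

Step 4
Reactants: 5 α-hydroxymethyl lactone
Product: 6 [(3R,4S,5S)-5-[(tert-butyldimethylsilyloxy)methyl]-4-(1,3-dioxolan-2-yl)-2-oxotetrahydrofuran-3-yl]methyl acetate
Conditions: Ac2O, pyridine, DMAP (cat.), CH2Cl2, 0 °C
Reagents that add atoms: acetic anhydride, CC(=O)OC(C)=O
Why: Routine O-acetylation turns C13 into a latent α-methylene group that is inert to acid, oxidants and weak bases and keeps C11 sp3, so the later C8 aldehyde cannot slide into conjugation with ring B.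

Step 5
Reactants: 6 silyl-protected acetoxymethyl lactone
Product: 7 [(3R,4S,5S)-4-(1,3-dioxolan-2-yl)-5-(hydroxymethyl)-2-oxotetrahydrofuran-3-yl]methyl acetate
Conditions: HF·pyridine, pyridine, THF, 0 °C → rt
Reagents that add atoms: none
Why: Fluoride-driven desilylation from a mildly acidic, non-basic source frees the C5 hydroxyl without E1cB loss of the C13 acetate, acetyl migration or acetal cleavage.

Step 6
Reactants: 7 C5 primary alcohol
Product: 8 [(3R,4S,5S)-4-(1,3-dioxolan-2-yl)-5-formyl-2-oxotetrahydrofuran-3-yl]methyl acetate (C5 aldehyde, used crude)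
Conditions: DMP, CH2Cl2, 0 °C → rt
Reagents that add atoms: none
Why: Dess–Martin oxidation works under essentially neutral conditions, so the α-acyloxy aldehyde keeps its C6 configuration, which is in any case the thermodynamically preferred trans arrangement.

Step 7
Reactants: 9 (triphenylphosphoranylidene)acetaldehyde
Product: 10 2-bromo-2-(triphenylphosphoranylidene)acetaldehyde
Conditions: NBS, CH2Cl2, −20 → 0 °C
Reagents that add atoms: N-bromosuccinimide, O=C1CCC(=O)N1Br
Why: Electrophilic α-halogenation of a stabilised ylide, in which the succinimide anion removes the remaining α-proton of the bromophosphonium ion and regenerates the ylide.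

Step 8
Reactants: 8 C5 aldehyde; 10 bromo(formyl) ylide
Product: 11 (Z)-2-bromo-3-(ring B)propenal: 8 with its CHO replaced by CH=C(Br)CHO, C3 formyl trans to C6 and Br cis to C6
Conditions: toluene, rt → 40 °C
Reagents that add atoms: none
Why: Wittig olefination with an α-substituted, carbonyl-stabilised ylide places the carbonyl group trans to the aldehyde residue, and the ylide is too weakly basic to epimerise C6 or eliminate the C13 acetate.

Step 9
Reactants: 11 (Z)-2-bromoenal; 12 (tributylstannyl)methanol
Product: 14 (E)-2-(acetoxymethyl)enal (C15H2OAc cis to C6; C3 formyl trans to C6), via hydroxymethyl enal 13 (not isolated)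
Conditions: Pd(PPh3)4 (5 mol %), 1,4-dioxane, 80 °C; then Ac2O, pyridine, DMAP (cat.), 0 °C → rt
Reagents that add atoms: acetic anhydride, CC(=O)OC(C)=O
Why: Stille hydroxymethylation of the electron-poor alkenyl bromide proceeds with retention of alkene geometry (which is also the thermodynamic geometry of a 2-substituted enal), so C15 ends cis to C6, and acetylation in the same flask protects the sensitive hydroxy enal at once.

Step 10
Reactants: 14 (E)-2-(acetoxymethyl)enal
Product: 15 (Z)-allylic alcohol (C3H2OH trans to C6; C15H2OAc cis to C6)
Conditions: NaBH4, CeCl3·7H2O, MeOH, −78 °C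
Reagents that add atoms: none
Why: Luche reduction attacks only the aldehyde in 1,2-fashion and spares the lactone and both acetates, while the low temperature holds back acetyl migration from O15 to O3, which would blur the C3/C15 differentiation.

Step 11
Reactants: 15 C3 allylic alcohol (used directly)
Product: 17 (E)-allylic chloride (C3H2Cl trans to C6) with dioxolane at C8, via allylic mesylate 16 (not isolated)
Conditions: MsCl, 2,4,6-collidine, LiCl, DMF, 0 °C
Reagents that add atoms: lithium chloride, [Li+].[Cl-]; methanesulfonyl chloride, CS(=O)(=O)Cl (its atoms stay only in 16)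
Why: Mesylation followed by direct SN2 chloride exchange at the primary allylic carbon is the standard way to allylic chlorides without allylic transposition or change of alkene geometry.

Step 12
Reactants: 17 allylic chloride with C8 dioxolane
Product: 18 C8 aldehyde (17 with the dioxolane replaced by CHO)
Conditions: TFA–H2O (9:1), CH2Cl2, 0 °C → rt
Reagents that add atoms: water, O
Why: Acid-catalysed acetal hydrolysis leaves the esters and the primary allylic chloride untouched, and the acidic medium avoids base-induced opening of the β-acyloxy aldehyde and epimerisation at C7.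

Step 13
Reactants: 19 3-chloro-2-(chloromethyl)prop-1-ene
Product: 20 2-methylenepropane-1,3-diylbis(tributylstannane)
Conditions: Bu3SnH, LDA, THF, 0 °C; then 19, −78 °C → rt
Reagents that add atoms: tributyltin hydride, CCCC[SnH](CCCC)CCCC
Why: Twofold SN2 displacement of the bis-allylic dichloride by tributylstannyllithium gives the bifunctional allyl donor in one operation.

Step 14
Reactants: 18 C8 aldehyde; 20 bis-stannane (excess)
Product: 21 (8S)-homoallylic alcohol bearing the C1 allyltributylstannane
Conditions: (S)-BINOL (20 mol %), Ti(OiPr)4 (10 mol %), 4 Å MS, CH2Cl2, −20 °C; aq NaHCO3; Et3N-washed silica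
Reagents that add atoms: none
Why: In this Keck-type catalytic asymmetric allylation one C–Sn bond of 20 reacts in SE2′ fashion, the (S)-ligand directs attack to the Si face of C8, which is the face also favoured by the Felkin–Anh model with the C7–C6 bond anti to the nucleophile (matched case, 8S), and the excess of the doubly activated 20 disfavours a second transfer from 21.

Step 15
Reactants: 21 C8 alcohol
Product: 23 seco chloride–stannane precursor (6R,7R,8S; E alkene; α-methylene lactone; C8 and C15 acetates), via triacetate 22 (not isolated)
Conditions: Ac2O, Et3N, DMAP (cat.), CH2Cl2, 0 °C; then DBU (1.2 equiv), 0 °C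
Reagents that add atoms: acetic anhydride, CC(=O)OC(C)=O
Why: Fast DMAP-catalysed acetylation caps O8 before it can translactonise onto C12, and DBU then removes the C13 acetate by E1cB elimination (the classical β-acyloxy route to α-methylene lactones) under conditions the allylstannane, the allylic chloride and the other acetates should tolerate.

Step 16
Reactants: 23 seco chloride–stannane precursor; 24 carbon monoxide
Product: 25 CNP0183179.1 (target)
Conditions: Pd2(dba)3 (5 mol %), P(2-furyl)3 (20 mol %), CO (3 atm), THF, 50 °C, 23 added by pump over 12 h (final ca. 1 mM)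
Reagents that add atoms: none
Why: Proposed new method: zerovalent palladium ionises the C3–Cl bond, far faster than either allylic ester, to a π-allyl complex of divalent palladium; CO inserts at the unhindered C3 terminus to give the acylpalladium chloride, the C1 allylstannane transmetallates, and reductive elimination forms C1–C2 with release of Bu3SnCl. The closest known chemistry is the intermolecular carbonylative Stille coupling of allyl chlorides with allylstannanes to unsymmetrical diallyl ketones, together with carbonylative Stille macrocyclisations of tethered halide–stannane pairs; the new element is the allyl–allyl pairing in a ring closure of this size. Ring A closes as a ten-membered carbocycle by reductive elimination from an eleven-membered acyl(η1-allyl)palladacycle, and slow addition at high dilution favours this over oligomerisation. No stereocentre is formed, and C6, C7 and C8 are not touched. The step needs CO uptake before C–C coupling (secured by CO pressure, which suppresses direct allyl–allyl coupling to a nine-membered ring), acylation at C3 with the C4=C5 geometry kept (the E chloride gives directly the π-allyl with C6 syn, so no isomerisation through C5 is required), and indifference to allylic transposition on the tin side (C1 and C14 are both CH2 termini of one 2-substituted allyl unit, so both modes give the same ketone). The neutral medium should leave the doubly β,γ-unsaturated ketone, both acetates and the α-methylene lactone intact.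

Compound list
1 | (S)-5-(hydroxymethyl)furan-2(5H)-one | OC[C@H]1OC(=O)C=C1 | starting material
2 | (S)-5-[(tert-butyldimethylsilyloxy)methyl]furan-2(5H)-one | CC(C)(C)[Si](C)(C)OC[C@H]1OC(=O)C=C1 | intermediate
3 | 1,3-dioxolane | C1COCO1 | starting material
4 | (4S,5S)-5-[(tert-butyldimethylsilyloxy)methyl]-4-(1,3-dioxolan-2-yl)dihydrofuran-2(3H)-one | CC(C)(C)[Si](C)(C)OC[C@H]1OC(=O)C[C@@H]1C2OCCO2 | intermediate
5 | (3R,4S,5S)-3-(hydroxymethyl) derivative of 4 | CC(C)(C)[Si](C)(C)OC[C@H]1OC(=O)[C@@H](CO)[C@@H]1C2OCCO2 | intermediate
6 | (3R,4S,5S)-3-(acetoxymethyl) derivative of 4 | CC(C)(C)[Si](C)(C)OC[C@H]1OC(=O)[C@@H](COC(C)=O)[C@@H]1C2OCCO2 | intermediate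
7 | [(3R,4S,5S)-4-(1,3-dioxolan-2-yl)-5-(hydroxymethyl)-2-oxotetrahydrofuran-3-yl]methyl acetate | OC[C@H]1OC(=O)[C@@H](COC(C)=O)[C@@H]1C2OCCO2 | intermediate
8 | [(3R,4S,5S)-4-(1,3-dioxolan-2-yl)-5-formyl-2-oxotetrahydrofuran-3-yl]methyl acetate | O=C[C@H]1OC(=O)[C@@H](COC(C)=O)[C@@H]1C2OCCO2 | intermediate
9 | (triphenylphosphoranylidene)acetaldehyde | O=CC=P(c1ccccc1)(c1ccccc1)c1ccccc1 | starting material
10 | 2-bromo-2-(triphenylphosphoranylidene)acetaldehyde | O=CC(Br)=P(c1ccccc1)(c1ccccc1)c1ccccc1 | intermediate
11 | (Z)-2-bromoenal (Br cis to C6; ring stereocentres as in 8) | O=C/C(Br)=C/[C@H]1OC(=O)[C@@H](COC(C)=O)[C@@H]1C2OCCO2 | intermediate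
12 | (tributylstannyl)methanol | OC[Sn](CCCC)(CCCC)CCCC | starting material
13 | (E)-2-(hydroxymethyl)enal (C15 cis to C6) | O=C/C(CO)=C/[C@H]1OC(=O)[C@@H](COC(C)=O)[C@@H]1C2OCCO2 | intermediate
14 | (E)-2-(acetoxymethyl)enal | O=C/C(COC(C)=O)=C/[C@H]1OC(=O)[C@@H](COC(C)=O)[C@@H]1C2OCCO2 | intermediate
15 | (Z)-allylic alcohol (C3–OH trans to C6) | OC/C(COC(C)=O)=C/[C@H]1OC(=O)[C@@H](COC(C)=O)[C@@H]1C2OCCO2 | intermediate
16 | (E)-allylic mesylate | CS(=O)(=O)OC/C(COC(C)=O)=C/[C@H]1OC(=O)[C@@H](COC(C)=O)[C@@H]1C2OCCO2 | intermediate
17 | (E)-allylic chloride with C8 dioxolane | ClC/C(COC(C)=O)=C/[C@H]1OC(=O)[C@@H](COC(C)=O)[C@@H]1C2OCCO2 | intermediate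
18 | (E)-allylic chloride with C8 aldehyde | ClC/C(COC(C)=O)=C/[C@H]1OC(=O)[C@@H](COC(C)=O)[C@@H]1C=O | intermediate
19 | 3-chloro-2-(chloromethyl)prop-1-ene | C=C(CCl)CCl | starting material
20 | 2-methylenepropane-1,3-diylbis(tributylstannane) | C=C(C[Sn](CCCC)(CCCC)CCCC)C[Sn](CCCC)(CCCC)CCCC | intermediate
21 | (8S)-homoallylic alcohol with C1 allyltributylstannane | ClC/C(COC(C)=O)=C/[C@H]1OC(=O)[C@@H](COC(C)=O)[C@@H]1[C@@H](O)CC(=C)C[Sn](CCCC)(CCCC)CCCC | intermediate
22 | (8S)-triacetate (C8, C13, C15) | ClC/C(COC(C)=O)=C/[C@H]1OC(=O)[C@@H](COC(C)=O)[C@@H]1[C@@H](OC(C)=O)CC(=C)C[Sn](CCCC)(CCCC)CCCC | intermediate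
23 | (6R,7R,8S)-seco precursor: (E)-C3 allylic chloride, C1 allyltributylstannane, α-methylene lactone, C8 and C15 acetates | ClC/C(COC(C)=O)=C/[C@H]1OC(=O)C(=C)[C@@H]1[C@@H](OC(C)=O)CC(=C)C[Sn](CCCC)(CCCC)CCCC | intermediate
24 | carbon monoxide | [C-]#[O+] | starting material
25 | CNP0183179.1, (6R,7R,8S), C4=C5 with C3 trans to C6 | C=C1CC(=O)C/C(COC(C)=O)=C/[C@H]2OC(=O)C(=C)[C@@H]2[C@@H](OC(C)=O)C1 | target

Total step count: 16. Longest linear sequence: 14 (steps 1–6, 8–12, 14–16); steps 7 and 13 prepare reagents on side branches.

Steps most likely to fail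

1. Step 16 (proposed new method). Several things may go wrong:
- The chain may oligomerise instead of cyclising.
- Allyl may couple to allyl before CO is taken up.
- The π-allyl complex may lose the C6 carboxylate by β-elimination.
- The skipped dienone may drift into conjugation on prolonged heating.

The fallback uses known chemistry and moves the ring closure from the metal to a polar carbonyl addition. It sets out from 23. Palladium-catalysed formylation of the allylic chloride (Pd(PPh3)4, CO, slow addition of Bu3SnH, THF, 50 °C) intercepts the acylpalladium species with hydride and should give the β,γ-unsaturated C2 aldehyde F1 with the stannane intact. BF3·OEt2 at −78 °C under high dilution then triggers the intramolecular allylstannane–aldehyde addition (SE2′). This forms C1–C2 and closes ring A as the macrocyclic C2 carbinol F2, of which either epimer serves. Dess–Martin oxidation comes back to the route at 25.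

2. Step 14. The catalyst may turn over slowly on the α-branched aldehyde, the product stannane may transfer a second time, protodestannylation may occur on work-up, or facial selectivity may be poor. The fallback sets out from 18 and 20. The addition is run with stoichiometric BF3·OEt2 (CH2Cl2, −78 °C), so that an open transition state under Felkin–Anh substrate control replaces the chiral catalyst, and 21 continues as before. The separated C8 epimer F3 is inverted by a Mitsunobu reaction with acetic acid (PPh3, DIAD, toluene, 0 °C). This gives the triacetate directly and comes back to the route at 22, from which DBU leads to 23.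

3. Step 9. Transfer of the sp3 carbon from tin may be slow. That would leave time for zerovalent palladium to ionise the allylic C6–O bond, for protodebromination, or for erosion of the alkene geometry. The fallback sets out from 8. Nozaki–Hiyama–Kishi coupling with 2-bromoallyl acetate (CrCl2, NiCl2 cat., DMF, rt) should give the 2-(acetoxymethyl)allylic alcohol F4 as C5 epimers. SOCl2 in Et2O at 0 °C then collapses its chlorosulfite by SNi′ through a chair-like six-membered transition state with C6 equatorial, which places the new CH2Cl trans to C6. This comes back to the route at 17 and bypasses 10–16.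

Further compounds
F1 | step 16 | seco C2 aldehyde with C1 allyltributylstannane (C3 trans to C6) | O=CC/C(COC(C)=O)=C/[C@H]1OC(=O)C(=C)[C@@H]1[C@@H](OC(C)=O)CC(=C)C[Sn](CCCC)(CCCC)CCCC
F2 | step 16 | macrocyclic C2 carbinol (2-dihydro-25, either C2 epimer) | C=C1CC(O)C/C(COC(C)=O)=C/[C@H]2OC(=O)C(=C)[C@@H]2[C@@H](OC(C)=O)C1
F3 | step 14 | (8R)-epimer of 21 | ClC/C(COC(C)=O)=C/[C@H]1OC(=O)[C@@H](COC(C)=O)[C@@H]1[C@H](O)CC(=C)C[Sn](CCCC)(CCCC)CCCC
F4 | step 9 | 2-(acetoxymethyl)allylic alcohol at C5 (C5 epimers) | C=C(COC(C)=O)C(O)[C@H]1OC(=O)[C@@H](COC(C)=O)[C@@H]1C2OCCO2
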